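**Retrosynthetic overview**
1. Target ⇐ ring C5=C6 by Saegusa–Ito dehydrogenation, tertiary alcohol by Mukaiyama hydration of a methallyl group, chroman pyran ring by Pd-catalysed aryl C–O closure ⇐ C6–CH2 bond by Giese addition of a β-hydroxyalkyl radical (chiral-pool iodohydrin) to a bicyclic enone.
2. Bicyclic enone ⇐ key step: radical 5-exo 1,6-cyclisation of (6S)-6-(3-bromopropyl)-5,6-dimethylcyclohexa-2,4-dienone, closing the cyclopentane at the bond between its CH2 (indenone C1) and the methyl-bearing fusion carbon C7a, with in-flask allyl transfer that also installs the C5 side-chain skeleton.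
3. Enabling feature: in the six-membered ring, fusion carbon C7a is linked to the C4 ketone through C7 and C6=C5, so at the dienone level (C4=O, C5=C6, C7=C7a) it is the δ-terminus of a vinylogous acceptor; the adjacent quaternary fusion carbon C3a (α to the ketone) carries the three-carbon arm, whose terminal radical can reach only C7a, 5-exo and cis.
4. Dienone ⇐ 2-methylcyclohex-2-enone by asymmetric conjugate methylation/enolate allylation (a relay stereocentre sets the quaternary carbon and is later erased), anti-Markovnikov HBr addition and two dehydrogenations.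
5. Ring order: cyclohexane (bought) → cyclopentane (key step) → pyran ring of the chroman (step 11); the arene is bought.

Key step: step 5

Assumption (remark on the chemistry): the magnesium enolate 2 is taken to be allylated anti to its C3 methyl group, as is usual for 2,3-disubstituted cyclohexanone enolates. The minor syn isomer would become the enantiomer of 7 after step 4, so it is removed by chromatography at the stage of 3.

**Step 1**
Reactants: 1 2-methylcyclohex-2-en-1-one
Product: 3 (2S,3R)-2,3-dimethyl-2-(prop-2-en-1-yl)cyclohexan-1-one, via magnesium enolate 2 (not isolated)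
Conditions: MeMgBr, CuBr·SMe2 (5 mol%), (R)-1-[(S)-2-(diphenylphosphino)ferrocenyl]ethyldicyclohexylphosphine or its mirror image (6 mol%, the enantiomer that gives 3R), t-BuOMe, −75 °C; then allyl iodide, DMPU, −20 °C to rt
Reagents that add atoms: methylmagnesium bromide C[Mg]Br; allyl iodide ICC=C
Why: Copper-catalysed asymmetric conjugate addition should set C3 (R) under catalyst control, and C-allylation of the tetrasubstituted enolate anti to that methyl group relays the chirality to the quaternary C2 (S).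

**Step 2**
Reactants: 3 (2S,3R)-2,3-dimethyl-2-(prop-2-en-1-yl)cyclohexan-1-one
Product: 4 (2S,3R)-2-(3-bromopropyl)-2,3-dimethylcyclohexan-1-one
Conditions: HBr (gas), AIBN (5 mol%), hexane, 0 °C, hν
Reagents that add atoms: hydrogen bromide Br
Why: Radical-chain anti-Markovnikov hydrobromination (Kharasch addition) of the monosubstituted alkene should place bromine on the terminal carbon without touching a stereocentre.

**Step 3**
Reactants: 4 (2S,3R)-2-(3-bromopropyl)-2,3-dimethylcyclohexan-1-one
Product: 6 (5R,6S)-6-(3-bromopropyl)-5,6-dimethylcyclohex-2-en-1-one, via silyl enol ether 5 (not isolated)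
Conditions: TMSOTf, Et3N, CH2Cl2, 0 °C; then Pd(OAc)2 (10 mol%), O2 (1 atm), DMSO, rt
Reagents that add atoms: none
Why: Saegusa–Ito dehydrogenation is regiodefined because the ketone can enolise only toward its CH2 side, the other α-carbon being quaternary.

**Step 4**
Reactants: 6 (5R,6S)-6-(3-bromopropyl)-5,6-dimethylcyclohex-2-en-1-one
Product: 7 (6S)-6-(3-bromopropyl)-5,6-dimethylcyclohexa-2,4-dien-1-one
Conditions: chloranil (1.5 equiv), t-BuOH, reflux; used at once
Reagents that add atoms: none
Why: Quinone dehydrogenation through the dienol (hydride loss from the allylic tertiary C5–H), the reaction type that turns 4-en-3-ones into 4,6-dien-3-ones, should give the linear dienone; the relay stereocentre C5 is erased and C6 keeps the chirality.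

**Step 5**
Reactants: 7 (6S)-6-(3-bromopropyl)-5,6-dimethylcyclohexa-2,4-dien-1-one
Product: 9 (3aS,7aS)-3a,7a-dimethyl-5-(2-methylprop-2-en-1-yl)-1,2,3,3a,7,7a-hexahydro-4H-inden-4-one, via deconjugated enone 8 (not isolated)
Conditions: tributyl(2-methylallyl)stannane (5 equiv), AIBN (0.3 equiv, portionwise), benzene (0.05 M), 80 °C; then DBU (0.3 equiv), rt
Reagents that add atoms: tributyl(2-methylallyl)stannane CC(=C)C[Sn](CCCC)(CCCC)CCCC
Why: Proposed new method: a stannyl radical abstracts bromine, the primary radical closes 5-exo-trig onto the methyl-bearing C5 of the dienone (its δ-carbon, a radical 1,6-conjugate addition), and the resulting 1-oxopentadienyl radical is allylated at the carbon α to the carbonyl by SH2' attack on the stannane, which releases the chain-carrying stannyl radical; DBU then moves the remaining ring double bond into conjugation and erases the uncontrolled C5 centre of 8. The closest known reactions are 5-exo radical cyclisations onto enones and dienoates terminated by Keck allyl transfer; trapping of a dienone-derived delocalised radical in this way is the new element. The cyclopentane closes in the 5-exo mode, and because the arm hangs from the quaternary carbon next to the attacked one, only cis fusion is geometrically possible, so the new quaternary centre C7a (S) is set by the existing C3a (S) with both methyl groups on one face. The step needs 5-exo over 6-endo closure (secured by conjugation, since only δ-attack gives a carbonyl-stabilised radical), cyclisation before direct allylation of the primary radical (unimolecular closure against a slow bimolecular transfer), and α- over γ-allylation (the γ-terminus is neopentylic, next to the new quaternary centre).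

**Step 6**
Reactants: 10 1-methoxy-3,5-dimethylbenzene
Product: 11 1-(bromomethyl)-3-methoxy-5-methylbenzene
Conditions: NBS (1.0 equiv), AIBN (cat.), PhCF3, 80 °C
Reagents that add atoms: N-bromosuccinimide O=C1CCC(=O)N1Br
Why: Wohl–Ziegler benzylic bromination under radical conditions in a non-polar solvent, stopped at partial conversion, should favour the monobromide over dibromide and ring bromination.

**Step 7**
Reactants: 11 1-(bromomethyl)-3-methoxy-5-methylbenzene; 12 [(2R)-2-methyloxiran-2-yl]methanol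
Product: 14 (2S)-4-(3-methoxy-5-methylphenyl)-2-methylbutane-1,2-diol, via benzylic Grignard reagent 13 (not isolated)
Conditions: Mg, Et2O, 0 °C (slow addition of 11); then CuI (10 mol%), 12 (0.45 equiv), THF, −40 to 0 °C; aq. NH4Cl
Reagents that add atoms: none
Why: Copper-catalysed SN2 opening of the 2,2-disubstituted epoxide at its CH2 terminus (one Grignard equivalent is spent on the hydroxyl) leaves the chiral-pool stereocentre untouched; the descriptor changes from R to S only through CIP priorities.

**Step 8**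
Reactants: 14 (2S)-4-(3-methoxy-5-methylphenyl)-2-methylbutane-1,2-diol
Product: 15 (2S)-4-(2-bromo-5-methoxy-3-methylphenyl)-2-methylbutane-1,2-diol
Conditions: NBS (1.05 equiv), MeCN, 0 °C to rt
Reagents that add atoms: N-bromosuccinimide O=C1CCC(=O)N1Br
Why: Electrophilic aromatic bromination in acetonitrile should go para to the methoxy group, which is the position between the ring methyl group and the side chain.

**Step 9**
Reactants: 15 (2S)-4-(2-bromo-5-methoxy-3-methylphenyl)-2-methylbutane-1,2-diol
Product: 16 (2S)-4-(2-bromo-5-methoxy-3-methylphenyl)-1-iodo-2-methylbutan-2-ol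
Conditions: I2, PPh3, imidazole, CH2Cl2, 0 °C to rt
Reagents that add atoms: iodine I-I
Why: Appel-type iodination should act only on the primary hydroxyl, and any epoxide formed by internal displacement is reopened by iodide at the primary carbon to the same iodohydrin.

**Step 10**
Reactants: 9 (3aS,7aS)-3a,7a-dimethyl-5-(2-methylprop-2-en-1-yl)-1,2,3,3a,7,7a-hexahydro-4H-inden-4-one; 16 (2S)-4-(2-bromo-5-methoxy-3-methylphenyl)-1-iodo-2-methylbutan-2-ol
Product: 17 (3aS,7aS)-6-[(2S)-4-(2-bromo-5-methoxy-3-methylphenyl)-2-hydroxy-2-methylbutyl]-3a,7a-dimethyl-5-(2-methylprop-2-en-1-yl)octahydro-4H-inden-4-one (C5/C6 epimer mixture)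
Conditions: 16 (1.5 equiv), (TMS)3SiH (1.6 equiv, syringe pump), AIBN (10 mol%), toluene, 80 °C
Reagents that add atoms: none
Why: Giese reaction in which the silyl radical takes iodine (far faster than aryl bromine), the β-hydroxyalkyl radical (no β-leaving group, so no fragmentation) adds to C6 of the enone and the α-keto radical is reduced by the silane; the C5/C6 centres form without control and are removed in step 13.

**Step 11**
Reactants: 17 (3aS,7aS)-6-[(2S)-4-(2-bromo-5-methoxy-3-methylphenyl)-2-hydroxy-2-methylbutyl]-3a,7a-dimethyl-5-(2-methylprop-2-en-1-yl)octahydro-4H-inden-4-one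
Product: 18 (3aS,7aS)-6-{[(2S)-6-methoxy-2,8-dimethyl-3,4-dihydro-2H-1-benzopyran-2-yl]methyl}-3a,7a-dimethyl-5-(2-methylprop-2-en-1-yl)octahydro-4H-inden-4-one
Conditions: Pd(OAc)2 (5 mol%), 2-(di-tert-butylphosphino)-1,1'-binaphthyl (6 mol%), Cs2CO3, toluene, 80 °C
Reagents that add atoms: none
Why: Palladium-catalysed intramolecular aryl C–O coupling of the tertiary alcohol with the ortho aryl bromide closes the six-membered pyran ring; the carbinol C–O bond is not broken, so the chroman stereocentre keeps its configuration.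

**Step 12**
Reactants: 18 (3aS,7aS)-6-{[(2S)-6-methoxy-2,8-dimethyl-3,4-dihydro-2H-1-benzopyran-2-yl]methyl}-3a,7a-dimethyl-5-(2-methylprop-2-en-1-yl)octahydro-4H-inden-4-one
Product: 19 (3aS,7aS)-5-(2-hydroxy-2-methylpropyl)-6-{[(2S)-6-methoxy-2,8-dimethyl-3,4-dihydro-2H-1-benzopyran-2-yl]methyl}-3a,7a-dimethyloctahydro-4H-inden-4-one
Conditions: Co(acac)2 (20 mol%), PhSiH3 (2.5 equiv), O2 (1 atm), i-PrOH, rt
Reagents that add atoms: dioxygen O=O
Why: Mukaiyama hydration (hydrogen-atom transfer to the 1,1-disubstituted alkene, O2 capture of the tertiary radical, reduction) should give the Markovnikov tertiary alcohol while the saturated ketone and aryl ether stay inert.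

**Step 13**
Reactants: 19 (3aS,7aS)-5-(2-hydroxy-2-methylpropyl)-6-{[(2S)-6-methoxy-2,8-dimethyl-3,4-dihydro-2H-1-benzopyran-2-yl]methyl}-3a,7a-dimethyloctahydro-4H-inden-4-one
Product: 22 (3aS,7aS)-5-(2-hydroxy-2-methylpropyl)-6-{[(2S)-6-methoxy-2,8-dimethyl-3,4-dihydro-2H-1-benzopyran-2-yl]methyl}-3a,7a-dimethyl-1,2,3,3a,7,7a-hexahydro-4H-inden-4-one (CNP0224132.2), via bis-silyl enol ether 20 (not isolated), via silyl ether enone 21 (not isolated)
Conditions: TMSOTf (3 equiv), Et3N (4 equiv), CH2Cl2, 0 °C to rt; then Pd(OAc)2 (1.1 equiv), MeCN, 40 °C; then 1 M HCl, THF, 0 °C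
Reagents that add atoms: none
Why: Saegusa–Ito oxidation in which enolisation is possible only toward C5 and palladation anti to the C6 substituent leaves the ring C6–H syn for β-hydride elimination, giving the tetrasubstituted enone; C5 and C6 become sp2, the three remaining stereocentres are untouched, and mild acid frees the tertiary alcohol.

**Compound list**
1 | 2-methylcyclohex-2-en-1-one | CC1=CCCCC1=O | starting material
2 | bromomagnesium (3R)-2,3-dimethylcyclohex-1-en-1-olate | Br[Mg]OC1=C(C)[C@H](C)CCC1 | intermediate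
3 | (2S,3R)-2,3-dimethyl-2-(prop-2-en-1-yl)cyclohexan-1-one | O=C1CCC[C@@H](C)[C@]1(C)CC=C | intermediate
4 | (2S,3R)-2-(3-bromopropyl)-2,3-dimethylcyclohexan-1-one | O=C1CCC[C@@H](C)[C@]1(C)CCCBr | intermediate
5 | {[(5R,6S)-6-(3-bromopropyl)-5,6-dimethylcyclohex-1-en-1-yl]oxy}trimethylsilane | C[Si](C)(C)OC1=CCC[C@@H](C)[C@]1(C)CCCBr | intermediate
6 | (5R,6S)-6-(3-bromopropyl)-5,6-dimethylcyclohex-2-en-1-one | O=C1C=CC[C@@H](C)[C@]1(C)CCCBr | intermediate
7 | (6S)-6-(3-bromopropyl)-5,6-dimethylcyclohexa-2,4-dien-1-one | O=C1C=CC=C(C)[C@]1(C)CCCBr | intermediate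
8 | (3aS,7aS)-3a,7a-dimethyl-5-(2-methylprop-2-en-1-yl)-1,2,3,3a,5,7a-hexahydro-4H-inden-4-one (both C5 epimers) | C1(CC(C)=C)C(=O)[C@@]2(C)CCC[C@@]2(C)C=C1 | intermediate
9 | (3aS,7aS)-3a,7a-dimethyl-5-(2-methylprop-2-en-1-yl)-1,2,3,3a,7,7a-hexahydro-4H-inden-4-one (cis-fused) | C1=C(CC(C)=C)C(=O)[C@@]2(C)CCC[C@@]2(C)C1 | intermediate
10 | 1-methoxy-3,5-dimethylbenzene | COc1cc(C)cc(C)c1 | starting material
11 | 1-(bromomethyl)-3-methoxy-5-methylbenzene | COc1cc(C)cc(CBr)c1 | intermediate
12 | [(2R)-2-methyloxiran-2-yl]methanol | OC[C@]1(C)CO1 | starting material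
13 | (3-methoxy-5-methylbenzyl)magnesium bromide | COc1cc(C)cc(C[Mg]Br)c1 | intermediate
14 | (2S)-4-(3-methoxy-5-methylphenyl)-2-methylbutane-1,2-diol | COc1cc(C)cc(CC[C@@](C)(CO)O)c1 | intermediate
15 | (2S)-4-(2-bromo-5-methoxy-3-methylphenyl)-2-methylbutane-1,2-diol | COc1cc(C)c(Br)c(CC[C@@](C)(CO)O)c1 | intermediate
16 | (2S)-4-(2-bromo-5-methoxy-3-methylphenyl)-1-iodo-2-methylbutan-2-ol | IC[C@@](C)(O)CCc1cc(OC)cc(C)c1Br | intermediate
17 | (3aS,7aS)-6-[(2S)-4-(2-bromo-5-methoxy-3-methylphenyl)-2-hydroxy-2-methylbutyl]-3a,7a-dimethyl-5-(2-methylprop-2-en-1-yl)octahydro-4H-inden-4-one (C5/C6 epimer mixture) | COc1cc(C)c(Br)c(CC[C@@](C)(CC2C(CC(C)=C)C(=O)[C@@]3(C)CCC[C@@]3(C)C2)O)c1 | intermediate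
18 | (3aS,7aS)-6-{[(2S)-6-methoxy-2,8-dimethyl-3,4-dihydro-2H-1-benzopyran-2-yl]methyl}-3a,7a-dimethyl-5-(2-methylprop-2-en-1-yl)octahydro-4H-inden-4-one (C5/C6 epimer mixture) | COc1cc(C)c2c(c1)CC[C@@](C)(CC1C(CC(C)=C)C(=O)[C@@]3(C)CCC[C@@]3(C)C1)O2 | intermediate
19 | (3aS,7aS)-5-(2-hydroxy-2-methylpropyl)-6-{[(2S)-6-methoxy-2,8-dimethyl-3,4-dihydro-2H-1-benzopyran-2-yl]methyl}-3a,7a-dimethyloctahydro-4H-inden-4-one (C5/C6 epimer mixture) | COc1cc(C)c2c(c1)CC[C@@](C)(CC1C(CC(C)(C)O)C(=O)[C@@]3(C)CCC[C@@]3(C)C1)O2 | intermediate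
20 | {[(3aS,7aS)-6-{[(2S)-6-methoxy-2,8-dimethyl-3,4-dihydro-2H-1-benzopyran-2-yl]methyl}-3a,7a-dimethyl-5-{2-methyl-2-[(trimethylsilyl)oxy]propyl}-2,3,3a,6,7,7a-hexahydro-1H-inden-4-yl]oxy}trimethylsilane | COc1cc(C)c2c(c1)CC[C@@](C)(CC1C(CC(C)(C)O[Si](C)(C)C)=C(O[Si](C)(C)C)[C@@]3(C)CCC[C@@]3(C)C1)O2 | intermediate
21 | (3aS,7aS)-6-{[(2S)-6-methoxy-2,8-dimethyl-3,4-dihydro-2H-1-benzopyran-2-yl]methyl}-3a,7a-dimethyl-5-{2-methyl-2-[(trimethylsilyl)oxy]propyl}-1,2,3,3a,7,7a-hexahydro-4H-inden-4-one | COc1cc(C)c2c(c1)CC[C@@](C)(CC1=C(CC(C)(C)O[Si](C)(C)C)C(=O)[C@@]3(C)CCC[C@@]3(C)C1)O2 | intermediate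
22 | (3aS,7aS)-5-(2-hydroxy-2-methylpropyl)-6-{[(2S)-6-methoxy-2,8-dimethyl-3,4-dihydro-2H-1-benzopyran-2-yl]methyl}-3a,7a-dimethyl-1,2,3,3a,7,7a-hexahydro-4H-inden-4-one | COc1cc(C)c2c(c1)CC[C@@](C)(CC1=C(CC(C)(C)O)C(=O)[C@@]3(C)CCC[C@@]3(C)C1)O2 | target

**Step count and risks**
Total step count: 13 (steps 1–5 bicyclic core, steps 6–9 side-arm fragment, steps 10–13 union and finish). Longest linear sequence: 9 steps (1–5, then 10–13).

Steps most likely to fail:

1. Step 5 (the step that carries the new-method label). The delocalised radical formed after ring closure may add too slowly to the stannane, so the chain dies by radical–radical coupling. Allyl transfer may also go to the γ-terminus, and the dienone may dimerise thermally (Diels–Alder) before it cyclises. The fallback uses known chemistry, sets out from 7 and comes back at 9. Reductive radical cyclisation of 7 with Bu3SnH (slow addition), AIBN, benzene, 80 °C, followed by DBU, should give (3aS,7aS)-3a,7a-dimethyl-1,2,3,3a,7,7a-hexahydro-4H-inden-4-one F1. α-Iodination with I2 and pyridine in CH2Cl2 should give (3aS,7aS)-5-iodo-3a,7a-dimethyl-1,2,3,3a,7,7a-hexahydro-4H-inden-4-one F2. Stille coupling of F2 with tributyl(2-methylallyl)stannane (Pd2(dba)3, AsPh3, CuI, NMP, 60 °C) then returns to 9.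

2. Step 10. The alkyl radical may be quenched by hydrogen-atom transfer before it adds to the α-substituted enone, and the methallyl group may be hydrosilylated once the iodide is consumed. The fallback closes the chroman first and forms the C–C bond by a nickel-mediated reductive conjugate addition with no hydrogen donor present; it sets out from 15 and comes back at 18. Silylation of the primary hydroxyl (TBSCl, imidazole) should give (2S)-4-(2-bromo-5-methoxy-3-methylphenyl)-1-[(tert-butyldimethylsilyl)oxy]-2-methylbutan-2-ol F3. The Pd-catalysed C–O closure of step 11 should give tert-butyl{[(2S)-6-methoxy-2,8-dimethyl-3,4-dihydro-2H-1-benzopyran-2-yl]methoxy}dimethylsilane F4. TBAF should free [(2S)-6-methoxy-2,8-dimethyl-3,4-dihydro-2H-1-benzopyran-2-yl]methanol F5, and I2, PPh3, imidazole in toluene at 80 °C should give (2S)-2-(iodomethyl)-6-methoxy-2,8-dimethyl-3,4-dihydro-2H-1-benzopyran F6. Reductive conjugate addition of F6 to 9 (NiCl2(dme) 10 mol%, neocuproine, Mn powder, Et3SiCl, DMF, rt) should give {[(3aS,7aS)-6-{[(2S)-6-methoxy-2,8-dimethyl-3,4-dihydro-2H-1-benzopyran-2-yl]methyl}-3a,7a-dimethyl-5-(2-methylprop-2-en-1-yl)-2,3,3a,6,7,7a-hexahydro-1H-inden-4-yl]oxy}triethylsilane F7. Hydrolysis of F7 with 1 M HCl in THF returns to 18.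

3. Step 13. β-Hydride elimination may go toward the side-chain methylene instead of the ring methine, and silyl enol ether formation at the hindered ketone may be incomplete. The fallback gives up kinetic regiocontrol and uses thermodynamic control; it sets out from 19 and comes back at 22. The oxidation is run as in step 13 without regard to regiochemistry, and the crude product, which then contains (3aS,7aS)-5-(2-hydroxy-2-methylpropylidene)-6-{[(2S)-6-methoxy-2,8-dimethyl-3,4-dihydro-2H-1-benzopyran-2-yl]methyl}-3a,7a-dimethyloctahydro-4H-inden-4-one F8, is not separated. It is equilibrated with RhCl3·3H2O (5 mol%) in EtOH at 70 °C (metal-hydride addition–elimination), which should move the double bond into the ring to the more substituted endocyclic enone 22.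

**Further compounds**
F1 | step 5 | (3aS,7aS)-3a,7a-dimethyl-1,2,3,3a,7,7a-hexahydro-4H-inden-4-one | C1=CC(=O)[C@@]2(C)CCC[C@@]2(C)C1
F2 | step 5 | (3aS,7aS)-5-iodo-3a,7a-dimethyl-1,2,3,3a,7,7a-hexahydro-4H-inden-4-one | IC1=CC[C@]2(C)CCC[C@]2(C)C1=O
F3 | step 10 | (2S)-4-(2-bromo-5-methoxy-3-methylphenyl)-1-[(tert-butyldimethylsilyl)oxy]-2-methylbutan-2-ol | COc1cc(C)c(Br)c(CC[C@@](C)(CO[Si](C)(C)C(C)(C)C)O)c1
F4 | step 10 | tert-butyl{[(2S)-6-methoxy-2,8-dimethyl-3,4-dihydro-2H-1-benzopyran-2-yl]methoxy}dimethylsilane | COc1cc(C)c2c(c1)CC[C@@](C)(CO[Si](C)(C)C(C)(C)C)O2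
F5 | step 10 | [(2S)-6-methoxy-2,8-dimethyl-3,4-dihydro-2H-1-benzopyran-2-yl]methanol | COc1cc(C)c2c(c1)CC[C@@](C)(CO)O2
F6 | step 10 | (2S)-2-(iodomethyl)-6-methoxy-2,8-dimethyl-3,4-dihydro-2H-1-benzopyran | IC[C@]1(C)CCc2cc(OC)cc(C)c2O1
F7 | step 10 | {[(3aS,7aS)-6-{[(2S)-6-methoxy-2,8-dimethyl-3,4-dihydro-2H-1-benzopyran-2-yl]methyl}-3a,7a-dimethyl-5-(2-methylprop-2-en-1-yl)-2,3,3a,6,7,7a-hexahydro-1H-inden-4-yl]oxy}triethylsilane | COc1cc(C)c2c(c1)CC[C@@](C)(CC1C(CC(C)=C)=C(O[Si](CC)(CC)CC)[C@@]3(C)CCC[C@@]3(C)C1)O2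
F8 | step 13 | (3aS,7aS)-5-(2-hydroxy-2-methylpropylidene)-6-{[(2S)-6-methoxy-2,8-dimethyl-3,4-dihydro-2H-1-benzopyran-2-yl]methyl}-3a,7a-dimethyloctahydro-4H-inden-4-one | COc1cc(C)c2c(c1)CC[C@@](C)(CC1C(=CC(C)(C)O)C(=O)[C@@]3(C)CCC[C@@]3(C)C1)O2
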